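The plan opens ring B (C1-C9-C5-C6-C7-C8) of the bicyclo[3.3.1]nonane at C5-C6 and trades the C7-H bond for a C6=C7 alkene. Forward, one operation turns a dearomatized, enolized acylphloroglucinol triketone into the target: a C5 radical closes ring B 6-endo onto C6, and the C7 radical then takes hydrogen on its exo face, which leaves the C7 prenyl endo, cis to the C2-C3-C4 bridge of ring A. The step exploits the C9 carbonyl inside ring B and the quaternary C1-C8 bond that holds the alkene over C5. The precursor carries C8-C7(=C6H2) on quaternary C1, set by an enantioselective dearomative Claisen shift.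

Key step: step 10

Remark 1 (labels): C1 and C5 are the bridgeheads (C1 next to C8), C2-C3-C4 is the benzoylated triketone bridge, C6-C7-C8 the bridge with the C7 prenyl and the C8 gem-dimethyl group, C9 the bridging carbonyl. Ring A is C1-C2-C3-C4-C5-C9 and ring B is C1-C9-C5-C6-C7-C8. The same labels are used for these atoms in all precursors, and descriptors refer to the tautomers drawn.

Remark 2 (assumption): the sense of induction of the ligand in step 8 cannot be predicted with confidence. (S,S)-tBu-box is written, and (R,R)-tBu-box takes its place if a first run shows the opposite sense at C1.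

Step 1
Reactants: 1 ethyl acetoacetate; 2 prenyl bromide (1-bromo-3-methylbut-2-ene)
Product: 3 ethyl 2-acetyl-5-methylhex-4-enoate (racemic)
Conditions: K2CO3, acetone, reflux (1 in slight excess)
Reagents that add atoms: none
Why: Acetoacetic ester alkylation: the stabilized β-keto ester enolate is C-alkylated by the reactive allylic bromide, and the excess of 1 holds back dialkylation.

Step 2
Reactants: 3 ethyl 2-acetyl-5-methylhex-4-enoate
Product: 4 ethyl 5-methyl-2-[1-(trifluoromethylsulfonyloxy)ethylidene]hex-4-enoate (enol triflate; either alkene geometry serves)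
Conditions: NaH, Et2O, 0 °C; then Tf2O, 0 °C
Reagents that add atoms: triflic anhydride, O=S(=O)(OS(=O)(=O)C(F)(F)F)C(F)(F)F
Why: O-sulfonylation of the sodium enolate of a β-keto ester gives the enol triflate, and its geometry is irrelevant because both β-substituents are methyl after step 3.

Step 3
Reactants: 4 enol triflate
Product: 5 ethyl 5-methyl-2-(propan-2-ylidene)hex-4-enoate
Conditions: Me2CuLi (from MeLi and CuI), Et2O, −78 → −20 °C
Reagents that add atoms: lithium dimethylcuprate, [Li+].C[Cu-]C
Why: Cuprate coupling of a β-triflyloxy enoate (conjugate addition, then loss of triflate) puts methyl in place of OTf and leaves the ester and the prenyl alkene untouched.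

Step 4
Reactants: 5 ethyl 5-methyl-2-(propan-2-ylidene)hex-4-enoate
Product: 6 isolavandulol, 5-methyl-2-(propan-2-ylidene)hex-4-en-1-ol
Conditions: i-Bu2AlH, CH2Cl2, −78 → 0 °C; aq. potassium sodium tartrate
Reagents that add atoms: none
Why: i-Bu2AlH reduces the conjugated ester in the 1,2 sense to the primary allylic alcohol and does not touch the two alkenes.

Step 5
Reactants: 7 2,4,6-trihydroxybenzophenone; 2 prenyl bromide (2 equiv)
Product: 8 clusiaphenone B, 3,5-diprenyl-2,4,6-trihydroxybenzophenone
Conditions: aq. KOH, 0 °C → rt
Reagents that add atoms: none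
Why: In aqueous base the phloroglucinol phenolate is C-prenylated at its two free ring carbons and rearomatizes after each alkylation (C-alkylation of a phenolate in a protic medium).

Step 6
Reactants: 8 clusiaphenone B
Product: 10 2,4-bis-O-TBS clusiaphenone B (silyl on the para oxygen O9 and on the ortho oxygen O4; O2-H free), via 4-O-TBS clusiaphenone B 9 (not isolated)
Conditions: TBSCl (2.2 equiv), imidazole, DMF, 0 °C → rt
Reagents that add atoms: tert-butyldimethylsilyl chloride, CC(C)(C)[Si](C)(C)Cl
Why: Phenol silylation takes the non-chelated para OH first (9), then one of the two equivalent chelated OH groups, and spares the last OH, which is now the only hydrogen-bond partner of the benzoyl oxygen; capping O4 removes the acidic chelating phenol that would otherwise bind the copper catalyst of step 8 or close onto the neighbouring prenyl group.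

Step 7
Reactants: 10 2,4-bis-O-TBS clusiaphenone B; 6 isolavandulol
Product: 11 aryl isolavandulyl ether at O2, [2-{[5-methyl-2-(propan-2-ylidene)hex-4-en-1-yl]oxy}-4,6-bis(tert-butyldimethylsilyloxy)-3,5-diprenylphenyl](phenyl)methanone
Conditions: PPh3, DIAD, toluene, 0 °C → rt
Reagents that add atoms: none
Why: Mitsunobu etherification: the acidic acylphloroglucinol OH protonates the betaine and its phenolate displaces the oxyphosphonium at the primary allylic CH2, which gives the O-alkyl product under neutral conditions and avoids the ring C-alkylation that a phenolate/halide reaction risks.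

Step 8
Reactants: 11 aryl isolavandulyl ether
Product: 12 C1-quaternary bis-silyl dienone, (6S)-2-benzoyl-3,5-bis(tert-butyldimethylsilyloxy)-6-(2,6-dimethyl-3-methylidenehept-5-en-2-yl)-4,6-bis(3-methylbut-2-en-1-yl)cyclohexa-2,4-dien-1-one (ring C6 is C1 of the labels)
Conditions: Cu(OTf)2 (10 mol %), (S,S)-tBu-box (11 mol %), 4 Å MS, CH2Cl2, −40 → −20 °C; cold filtration through neutral alumina, used crude
Reagents that add atoms: none
Why: Proposed new method: the bisoxazoline-Cu(OTf)2 complex (divalent copper) should bind the ether oxygen O2 and the benzoyl oxygen as a six-membered chelate (the two silyl ethers are poor donors), which polarizes the O2-CH2 bond and lets a charge-accelerated aromatic Claisen [3,3] shift carry the CMe2 terminus to the prenyl-bearing ortho carbon C1 at a temperature below that of the onward Cope shift to C5; the ligand shields one face of ring A so that the C1-C8 bond forms with C1 (S); the closest known reaction types are the copper-catalysed enantioselective dearomative Claisen rearrangement of allyl 2-naphthyl ethers with a chelating ortho carbonyl group and the copper-bisoxazoline Claisen rearrangement of 2-alkoxycarbonyl allyl vinyl ethers, neither of which has been shown for a fully substituted acylphloroglucinol ether or for an allyl terminus that forms two adjacent quaternary carbons.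

Step 9
Reactants: 12 bis-silyl dienone
Product: 13 enolized triketone, (6R)-4-benzoyl-3,5-dihydroxy-6-(2,6-dimethyl-3-methylidenehept-5-en-2-yl)-2,6-bis(3-methylbut-2-en-1-yl)cyclohexa-2,4-dien-1-one (ring C6 is C1 of the labels; same spatial arrangement as in 12, the descriptor changes with the tautomer)
Conditions: Bu4NF, AcOH, THF, 0 °C
Reagents that add atoms: none
Why: Buffered fluoride cleaves both silyl enol ethers (O4 and O9) and the freed vinylogous acid settles as the chelated enol, while quaternary C1 cannot epimerize.

Step 10
Reactants: 13 enolized triketone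
Product: 14 target CID5471610, (3Z)-3-[hydroxy(phenyl)methylidene]-8,8-dimethyl-1,5,7-tris(3-methylbut-2-en-1-yl)bicyclo[3.3.1]nonane-2,4,9-trione with C1 (S), C5 (R), C7 (S) in the labels of remark 1, C7 prenyl endo
Conditions: 4CzIPN (3 mol %), 2,4,6-triisopropylbenzenethiol (10 mol %), Cs2CO3 (0.3 equiv), degassed MeCN, 450 nm LEDs, rt; aq. citric acid work-up
Reagents that add atoms: none
Why: Proposed new method: photoexcited 4CzIPN should oxidize the caesium enolate of 13 by one electron to a triketone radical with spin at the prenyl-bearing C5, which adds to the CH2 terminus C6 of the 1,1-disubstituted alkene and thereby closes ring B (C1-C9-C5-C6-C7-C8) onto ring A in the 6-endo-trig mode, giving the bicyclo[3.3.1]nonane and a tertiary C7 radical; the arenethiol then gives hydrogen to C7 and the thiyl radical is reduced back to thiolate by the reduced photocatalyst, so that the step is a redox-neutral isomerization. The closest known reaction types are the Mn(OAc)3 (trivalent manganese) oxidative radical cyclizations of dearomatized acylphloroglucinols onto prenyl groups and the photoredox/thiol hydroalkylation of unactivated alkenes with 1,3-dicarbonyl compounds. C5 follows from C1, because the three-atom tether C8-C7-C6 can reach C5 only on the face of ring A on which it already sits. C7 is set in the hydrogen transfer: the C2-C3-C4 bridge covers the endo face of the planar C7 radical, so the bulky thiol should deliver hydrogen to the exo face and leave the prenyl endo. The step needs C5-to-C6 closure to outrun 5-exo attack of C5 on the C1 prenyl group and closure from C3, and it needs the C7 radical to be trapped before it adds to a neighbouring prenyl group. This is expected because the unsubstituted C6 terminus is the best acceptor for the electrophilic C5 radical and is held over C5 by the C8 gem-dimethyl group and quaternary C1, the C9 carbonyl inside the forming ring favours 6-endo over 5-exo closure, C7 is fully substituted, C3 stays tied up in the chelated benzoyl enol, and the thiol loading sets the rate of hydrogen transfer.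

Compound list
1 | ethyl acetoacetate | CCOC(=O)CC(C)=O | starting material
2 | prenyl bromide (1-bromo-3-methylbut-2-ene) | CC(C)=CCBr | starting material
3 | ethyl 2-acetyl-5-methylhex-4-enoate (racemic) | CCOC(=O)C(CC=C(C)C)C(C)=O | intermediate
4 | ethyl 5-methyl-2-[1-(trifluoromethylsulfonyloxy)ethylidene]hex-4-enoate (geometry not fixed) | CCOC(=O)C(CC=C(C)C)=C(C)OS(=O)(=O)C(F)(F)F | intermediate
5 | ethyl 5-methyl-2-(propan-2-ylidene)hex-4-enoate | CCOC(=O)C(CC=C(C)C)=C(C)C | intermediate
6 | isolavandulol, 5-methyl-2-(propan-2-ylidene)hex-4-en-1-ol | CC(C)=CCC(CO)=C(C)C | intermediate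
7 | 2,4,6-trihydroxybenzophenone | O=C(c1ccccc1)c1c(O)cc(O)cc1O | starting material
8 | clusiaphenone B | O=C(c1ccccc1)c1c(O)c(CC=C(C)C)c(O)c(CC=C(C)C)c1O | intermediate
9 | 4-O-TBS clusiaphenone B | O=C(c1ccccc1)c1c(O)c(CC=C(C)C)c(O[Si](C)(C)C(C)(C)C)c(CC=C(C)C)c1O | intermediate (not isolated)
10 | 2,4-bis-O-TBS clusiaphenone B | O=C(c1ccccc1)c1c(O)c(CC=C(C)C)c(O[Si](C)(C)C(C)(C)C)c(CC=C(C)C)c1O[Si](C)(C)C(C)(C)C | intermediate
11 | aryl isolavandulyl ether at O2 (bis-TBS) | O=C(c1ccccc1)c1c(O[Si](C)(C)C(C)(C)C)c(CC=C(C)C)c(O[Si](C)(C)C(C)(C)C)c(CC=C(C)C)c1OCC(CC=C(C)C)=C(C)C | intermediate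
12 | C1-quaternary bis-silyl dienone, C1 (S) | O=C(c1ccccc1)C1=C(O[Si](C)(C)C(C)(C)C)C(CC=C(C)C)=C(O[Si](C)(C)C(C)(C)C)[C@](CC=C(C)C)(C(C)(C)C(=C)CC=C(C)C)C1=O | intermediate
13 | enolized triketone with C8-C7(=C6H2) on C1, C1 (R) in this tautomer | O=C(c1ccccc1)C1=C(O)[C@@](CC=C(C)C)(C(C)(C)C(=C)CC=C(C)C)C(=O)C(CC=C(C)C)=C1O | intermediate
14 | CID5471610, C1 (S), C5 (R), C7 (S), C7 prenyl endo | CC(C)=CC[C@H]1C[C@@]2(CC=C(C)C)C(=O)/C(=C(/O)c3ccccc3)C(=O)[C@](CC=C(C)C)(C2=O)C1(C)C | target

Total step count: 10 steps.
Longest linear sequence: 8 steps (steps 1-4, then 7-10, from ethyl acetoacetate). The arene branch (steps 5-10) is 6 steps.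

Steps most likely to fail

1. Step 10 (proposed new method). The C5 radical may instead close 5-exo onto the C1 prenyl group and cascade on to the C5 prenyl group. Hydrogen may also reach C7 from the endo face (poor facial selectivity), or the product enolate may be re-oxidized under the light. The fallback uses known chemistry, sets out from 8 and comes back to the route at 14.
   - Bought (R)-lavandulol, (2R)-5-methyl-2-(prop-1-en-2-yl)hex-4-en-1-ol, is turned into (R)-lavandulyl triflate F1 (Tf2O, 2,6-lutidine, CH2Cl2, −78 °C), which is used at once.
   - The lithium phenolate of 8 (LiN(SiMe3)2, THF, 0 °C) is C-alkylated by F1 at a prenyl-bearing ring carbon (alkylative dearomatization). This gives the dearomatized lavandulyl triketone F2, whose new quaternary carbon C5 and lavandulyl carbon C7 are configured as in 14, together with its C5 epimer F3; no control at C5 is expected.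
   - In HCO2H at rt the isopropenyl group is protonated and the tertiary C8 cation is captured by the enol carbon C1, which closes ring B at C1-C8 (cationic cyclization). F2 can only give 14 with the C7 prenyl endo, whereas F3 gives the C7-exo diastereomer F4 of the opposite bicyclic series, which is removed by chromatography.

2. Step 8 (proposed new method). The copper-bound ether may ionize to an allyl cation/aryloxide pair that recombines with [1,3] connectivity or without face control. An onward Cope shift to C5 or a low enantioselectivity are the other failure processes. The fallback uses known chemistry, sets out from 11 and comes back at 13.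
   - The Claisen shift is run without chiral control, with Eu(fod)3, tris(6,6,7,7,8,8,8-heptafluoro-2,2-dimethyloctane-3,5-dionato)europium (10 mol %), in CHCl3 at 50 °C, to give the racemic bis-silyl dienone F5.
   - Bu4NF/AcOH in THF at 0 °C gives the racemic triketone F6.
   - F6 is resolved by preparative HPLC on a cellulose carbamate chiral stationary phase. The enantiomer that is 13 goes on to step 10.

3. Step 7. Attack of the hindered, hydrogen-bonded phenol on the alkoxyphosphonium may be slow, so that elimination of the activated alcohol or silyl transfer between phenolic oxygens takes over. The fallback sets out from 6 (with 10) and comes back at 11.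
   - 6 is converted into isolavandulyl bromide F7 (CBr4, PPh3, CH2Cl2, 0 °C).
   - 10 is O-alkylated with F7 under Williamson conditions (K2CO3, acetone, rt → 40 °C), where the potassium phenolate in a polar aprotic medium favours attack through oxygen.

Further compounds
F1 | step 10 | (R)-lavandulyl triflate | C=C(C)[C@@H](CC=C(C)C)COS(=O)(=O)C(F)(F)F
F2 | step 10 | dearomatized lavandulyl triketone, C5 and C7 as in 14 | C=C(C)[C@@H](CC=C(C)C)C[C@@]1(CC=C(C)C)C(=O)C(C(=O)c2ccccc2)=C(O)C(CC=C(C)C)=C1O
F3 | step 10 | C5 epimer of F2 | C=C(C)[C@@H](CC=C(C)C)C[C@]1(CC=C(C)C)C(=O)C(C(=O)c2ccccc2)=C(O)C(CC=C(C)C)=C1O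
F4 | step 10 | C7-exo diastereomer of 14 (C1 and C5 inverted, C7 unchanged) | CC(C)=CC[C@H]1C[C@]2(CC=C(C)C)C(=O)/C(=C(/O)c3ccccc3)C(=O)[C@@](CC=C(C)C)(C2=O)C1(C)C
F5 | step 8 | racemic bis-silyl dienone (racemate of 12) | O=C(c1ccccc1)C1=C(O[Si](C)(C)C(C)(C)C)C(CC=C(C)C)=C(O[Si](C)(C)C(C)(C)C)C(CC=C(C)C)(C(C)(C)C(=C)CC=C(C)C)C1=O
F6 | step 8 | racemic enolized triketone (racemate of 13) | O=C(c1ccccc1)C1=C(O)C(CC=C(C)C)(C(C)(C)C(=C)CC=C(C)C)C(=O)C(CC=C(C)C)=C1O
F7 | step 7 | isolavandulyl bromide, 3-(bromomethyl)-2,6-dimethylhepta-2,5-diene | CC(C)=CCC(CBr)=C(C)C
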